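**Plan**

- Retrosynthesis: the C1'–C(=O) aryl ketone bond is cut first (C1' aryllithium plus the Weinreb amide of (E)-4-hydroxycinnamic acid). Ring A is then cut at C1'–C2', C3'–C4' and C4'–C5' into a dienyl diazo ketone (C4' with its oxygen, C1', C6', C5' and the C5' prenyl) and a siloxyalkyne (C2' with its oxygen, C3' with its prenyl).
- Enabling feature: ring A is a resorcinol (oxygen on C2' and C4') whose C3', between the two oxygens, carries a carbon substituent (prenyl). A second prenyl sits on C5' next to C4'–OH, and C1' and C6' can be CH before acylation. A vinylketene and an ynol ether assemble exactly this pattern.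
- Forward: three short arms give diazo ketone 6, siloxyalkyne 12 and amide 22. Ring A is the only ring made (step 6, from two open-chain partners); ring B is bought. Silyl-to-MOM exchange, MOM-directed lithiation at C1', acylation with 22 and acidic removal of three MOM groups finish the chalcone.
- Stereochemistry: the target has no stereocentre. Its (E)-enone alkene is that of (E)-4-hydroxycinnamic acid, carried through unchanged. The (E)-alkene of 6 comes from a stabilised-ylide Wittig reaction and ends inside the aromatic ring.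

Key step: step 6

Assumption: diketone 5 is drawn in its diketo form although it should be largely enolised, and 8 is taken as the commercial THF solution.

**Route**

Step 1
Reactants: 1 4-methylpent-3-en-1-ol; 2 1-(triphenylphosphoranylidene)propan-2-one
Product: 4 (E)-7-methylocta-3,6-dien-2-one, via 4-methylpent-3-enal 3 (not isolated)
Conditions: Dess–Martin periodinane, NaHCO3, CH2Cl2, 0 °C → rt; then 2, rt
Reagents that add atoms: none
Why: Buffered Dess–Martin oxidation should give the β,γ-unsaturated aldehyde under near-neutral conditions, and the stabilised ylide traps it in the same flask (Wittig olefination, (E)-selective) before the double bond can move into conjugation.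

Step 2
Reactants: 4 (E)-7-methylocta-3,6-dien-2-one
Product: 5 (E)-1,1,1-trifluoro-9-methyldeca-5,8-diene-2,4-dione
Conditions: LiN(SiMe3)2, THF, −78 °C; CF3CO2CH2CF3, −78 °C; aq HCl work-up, crude product taken on
Reagents that add atoms: 2,2,2-trifluoroethyl trifluoroacetate, O=C(OCC(F)(F)F)C(F)(F)F
Why: The lithium amide should remove a proton kinetically from the α' methyl group of the (E)-enone, and Claisen-type trifluoroacetylation of the cross-conjugated enolate activates that carbon for diazo transfer.

Step 3
Reactants: 5 (E)-1,1,1-trifluoro-9-methyldeca-5,8-diene-2,4-dione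
Product: 6 (E)-1-diazo-7-methylocta-3,6-dien-2-one
Conditions: MsN3, Et3N, H2O (1 equiv), MeCN, rt
Reagents that add atoms: methanesulfonyl azide, CS(=O)(=O)N=[N+]=[N-]
Why: Detrifluoroacetylative (deacylative Regitz-type) diazo transfer: the diketone enolate adds to the sulfonyl azide and loss of the trifluoroacetyl group leaves the α'-diazo enone under mild amine base that should spare the skipped diene.

Step 4
Reactants: 7 1-bromo-3-methylbut-2-ene; 8 ethynylmagnesium bromide
Product: 9 5-methylhex-4-en-1-yne
Conditions: CuCl (cat.), THF, 0 → 40 °C; product distilled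
Reagents that add atoms: none
Why: Copper-catalysed coupling of an alkynyl Grignard reagent with a primary allylic bromide should occur at the unhindered CH2 terminus of the prenyl unit (SN2 mode) and give the linear 1,4-enyne.

Step 5
Reactants: 9 5-methylhex-4-en-1-yne
Product: 12 triisopropyl[(5-methylhex-4-en-1-yn-1-yl)oxy]silane, via lithium acetylide 10 (not isolated), via lithium ynolate 11 (not isolated)
Conditions: n-BuLi, THF, −78 °C; LiOOt-Bu (from t-BuOOH, LiN(SiMe3)2), −78 → 0 °C; iPr3SiOTf, −78 → 0 °C
Reagents that add atoms: tert-butyl hydroperoxide, CC(C)(C)OO; triisopropylsilyl trifluoromethanesulfonate, CC(C)[Si](OS(=O)(=O)C(F)(F)F)(C(C)C)C(C)C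
Why: Oxygen transfer from lithium tert-butyl peroxide to the lithium acetylide (acetylide-to-ynolate oxidation) followed by O-silylation of the ynolate with the bulky silyl triflate, which prefers oxygen over carbon, should give the siloxyalkyne.

Step 6
Reactants: 6 (E)-1-diazo-7-methylocta-3,6-dien-2-one; 12 triisopropyl[(5-methylhex-4-en-1-yn-1-yl)oxy]silane
Product: 17 2,6-bis(3-methylbut-2-en-1-yl)-3-[(triisopropylsilyl)oxy]phenol, via vinylketene 13 (not isolated), via vinylcyclobutenone 14 (not isolated), via dienylketene 15 (not isolated), via cyclohexadienone 16 (not isolated)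
Conditions: hν (254 nm, low-pressure mercury lamp, quartz), ClCH2CH2Cl, rt; then 80 °C
Reagents that add atoms: none
Why: Light expels N2 from 6 and the dienyl group shifts from the carbonyl carbon to the carbene carbon (photochemical Wolff rearrangement) to give vinylketene 13, whose C=O carbon (future C4') and α-carbon (future C1') add across the polarised triple bond of 12 in a [2+2] cycloaddition to give 4-vinylcyclobutenone 14. Heating opens 14 by reversible conrotatory 4π electrocyclic cleavage of the C4'–C1' bond to dienylketene 15, and ring A closes by thermally allowed disrotatory 6π electrocyclisation between the ketene carbon C4' and the diene terminus C5' to cyclohexadienone 16, which tautomerises to phenol 17; the four-membered ring is only a relay. This is the diazo ketone (second-generation) form of the Danheiser benzannulation, which with siloxyalkynes is known to give resorcinol monosilyl ethers. No stereocentre survives, because the sp3 carbons of 14 and 16 are erased on aromatisation. The step needs one regiochemical outcome in the [2+2], and the ynol ether secures it: its nucleophilic carbon is the one remote from oxygen, so the prenyl-bearing carbon bonds to the electrophilic ketene C=O carbon and that prenyl lands on C3' between the two oxygens. Chemoselectivity rests on the ynol ether being a far better ketene partner than the trisubstituted prenyl alkenes and on the (E)-alkene of 13 holding the side-chain olefin out of reach of the ketene.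

Step 7
Reactants: 17 2,6-bis(3-methylbut-2-en-1-yl)-3-[(triisopropylsilyl)oxy]phenol
Product: 18 2,4-bis(3-methylbut-2-en-1-yl)benzene-1,3-diol
Conditions: Bu4NF, AcOH, THF, 0 °C
Reagents that add atoms: none
Why: Fluoride cleaves the aryl silyl ether through Si–F bond formation, and the acetic acid buffer keeps the electron-rich resorcinol from standing as a phenoxide.

Step 8
Reactants: 18 2,4-bis(3-methylbut-2-en-1-yl)benzene-1,3-diol
Product: 19 1,3-bis(methoxymethoxy)-2,4-bis(3-methylbut-2-en-1-yl)benzene
Conditions: NaH, MOMCl, THF–DMF, 0 °C → rt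
Reagents that add atoms: chloromethyl methyl ether, COCCl
Why: Williamson-type O-alkylation of both sodium phenoxides by the hard electrophile MOMCl; NaH is chosen because the C4' hydroxyl is flanked by two prenyl groups.

Step 9
Reactants: 20 (E)-4-hydroxycinnamic acid
Product: 21 (E)-3-(4-hydroxyphenyl)-N-methoxy-N-methylprop-2-enamide
Conditions: MeNHOMe·HCl, EDC·HCl, HOBt, N-methylmorpholine, DMF, 0 °C → rt
Reagents that add atoms: N,O-dimethylhydroxylamine hydrochloride, CNOC.Cl
Why: Carbodiimide amide coupling through the HOBt active ester, in which the amine should outcompete the free phenol and the (E)-alkene is untouched.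

Step 10
Reactants: 21 (E)-3-(4-hydroxyphenyl)-N-methoxy-N-methylprop-2-enamide
Product: 22 (E)-N-methoxy-3-[4-(methoxymethoxy)phenyl]-N-methylprop-2-enamide
Conditions: MOMCl, iPr2NEt, CH2Cl2, 0 °C → rt
Reagents that add atoms: chloromethyl methyl ether, COCCl
Why: O-alkylation of the phenol under amine base gives an acetal ether that will survive the aryllithium of the next step.

Step 11
Reactants: 19 1,3-bis(methoxymethoxy)-2,4-bis(3-methylbut-2-en-1-yl)benzene; 22 (E)-N-methoxy-3-[4-(methoxymethoxy)phenyl]-N-methylprop-2-enamide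
Product: 25 (E)-1-[2,4-bis(methoxymethoxy)-3,5-bis(3-methylbut-2-en-1-yl)phenyl]-3-[4-(methoxymethoxy)phenyl]prop-2-en-1-one, via aryllithium 23 (not isolated), via tetrahedral lithium adduct 24 (not isolated)
Conditions: n-BuLi, TMEDA, THF, −20 → 0 °C; then 22, −78 → 0 °C; AcOH quench
Reagents that add atoms: none
Why: Directed ortho-metalation, in which the C2' MOM ether should deliver n-BuLi to C1'–H (the only ring hydrogen next to an oxygen), followed by 1,2-addition of the aryllithium to the Weinreb amide to a chelated adduct that releases the enone only on quenching, so over-addition is avoided.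

Step 12
Reactants: 25 (E)-1-[2,4-bis(methoxymethoxy)-3,5-bis(3-methylbut-2-en-1-yl)phenyl]-3-[4-(methoxymethoxy)phenyl]prop-2-en-1-one
Product: 26 (E)-1-[2,4-dihydroxy-3,5-bis(3-methylbut-2-en-1-yl)phenyl]-3-(4-hydroxyphenyl)prop-2-en-1-one
Conditions: 3 M aq HCl, MeOH, rt → 40 °C
Reagents that add atoms: none
Why: Acid-catalysed acetal cleavage (transacetalisation to methanol) frees the three phenols under conditions mild enough that the ortho-prenyl phenols should not cyclise and the 2'-hydroxychalcone should stay open.

**Compound list**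

1 | 4-methylpent-3-en-1-ol | CC(C)=CCCO | starting material
2 | 1-(triphenylphosphoranylidene)propan-2-one | CC(=O)C=P(c1ccccc1)(c1ccccc1)c1ccccc1 | starting material
3 | 4-methylpent-3-enal (not isolated) | CC(C)=CCC=O | intermediate
4 | (E)-7-methylocta-3,6-dien-2-one | CC(=O)/C=C/CC=C(C)C | intermediate
5 | (E)-1,1,1-trifluoro-9-methyldeca-5,8-diene-2,4-dione | CC(C)=CC/C=C/C(=O)CC(=O)C(F)(F)F | intermediate
6 | (E)-1-diazo-7-methylocta-3,6-dien-2-one | CC(C)=CC/C=C/C(=O)C=[N+]=[N-] | intermediate
7 | 1-bromo-3-methylbut-2-ene | CC(C)=CCBr | starting material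
8 | ethynylmagnesium bromide | C#C[Mg]Br | starting material
9 | 5-methylhex-4-en-1-yne | C#CCC=C(C)C | intermediate
10 | (5-methylhex-4-en-1-yn-1-yl)lithium (not isolated) | [Li]C#CCC=C(C)C | intermediate
11 | lithium 5-methylhex-4-en-1-yn-1-olate (not isolated) | [Li+].[O-]C#CCC=C(C)C | intermediate
12 | triisopropyl[(5-methylhex-4-en-1-yn-1-yl)oxy]silane | CC(C)=CCC#CO[Si](C(C)C)(C(C)C)C(C)C | intermediate
13 | (3E)-7-methylocta-1,3,6-trien-1-one, vinylketene (not isolated) | O=C=C/C=C/CC=C(C)C | intermediate
14 | 4-[(1E)-5-methylhexa-1,4-dien-1-yl]-2-(3-methylbut-2-en-1-yl)-3-[(triisopropylsilyl)oxy]cyclobut-2-en-1-one, racemic (not isolated) | CC(C)=CC/C=C/C1C(=O)C(CC=C(C)C)=C1O[Si](C(C)C)(C(C)C)C(C)C | intermediate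
15 | (3E,5E)-9-methyl-2-(3-methylbut-2-en-1-yl)-3-[(triisopropylsilyl)oxy]deca-1,3,5,8-tetraen-1-one, dienylketene (not isolated) | O=C=C(CC=C(C)C)/C(O[Si](C(C)C)(C(C)C)C(C)C)=C\C=C\CC=C(C)C | intermediate
16 | 2,6-bis(3-methylbut-2-en-1-yl)-3-[(triisopropylsilyl)oxy]cyclohexa-2,4-dien-1-one, racemic (not isolated) | CC(C)=CCC1C=CC(O[Si](C(C)C)(C(C)C)C(C)C)=C(CC=C(C)C)C1=O | intermediate
17 | 2,6-bis(3-methylbut-2-en-1-yl)-3-[(triisopropylsilyl)oxy]phenol | CC(C)=CCc1ccc(O[Si](C(C)C)(C(C)C)C(C)C)c(CC=C(C)C)c1O | intermediate
18 | 2,4-bis(3-methylbut-2-en-1-yl)benzene-1,3-diol | CC(C)=CCc1ccc(O)c(CC=C(C)C)c1O | intermediate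
19 | 1,3-bis(methoxymethoxy)-2,4-bis(3-methylbut-2-en-1-yl)benzene | COCOc1ccc(CC=C(C)C)c(OCOC)c1CC=C(C)C | intermediate
20 | (E)-4-hydroxycinnamic acid | O=C(O)/C=C/c1ccc(O)cc1 | starting material
21 | (E)-3-(4-hydroxyphenyl)-N-methoxy-N-methylprop-2-enamide | CON(C)C(=O)/C=C/c1ccc(O)cc1 | intermediate
22 | (E)-N-methoxy-3-[4-(methoxymethoxy)phenyl]-N-methylprop-2-enamide | CON(C)C(=O)/C=C/c1ccc(OCOC)cc1 | intermediate
23 | [2,4-bis(methoxymethoxy)-3,5-bis(3-methylbut-2-en-1-yl)phenyl]lithium (not isolated) | [Li]c1cc(CC=C(C)C)c(OCOC)c(CC=C(C)C)c1OCOC | intermediate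
24 | lithium (E)-1-[2,4-bis(methoxymethoxy)-3,5-bis(3-methylbut-2-en-1-yl)phenyl]-1-[methoxy(methyl)amino]-3-[4-(methoxymethoxy)phenyl]prop-2-en-1-olate, racemic (not isolated) | [Li+].[O-]C(/C=C/c1ccc(OCOC)cc1)(N(C)OC)c1cc(CC=C(C)C)c(OCOC)c(CC=C(C)C)c1OCOC | intermediate
25 | (E)-1-[2,4-bis(methoxymethoxy)-3,5-bis(3-methylbut-2-en-1-yl)phenyl]-3-[4-(methoxymethoxy)phenyl]prop-2-en-1-one | COCOc1ccc(/C=C/C(=O)c2cc(CC=C(C)C)c(OCOC)c(CC=C(C)C)c2OCOC)cc1 | intermediate
26 | (E)-1-[2,4-dihydroxy-3,5-bis(3-methylbut-2-en-1-yl)phenyl]-3-(4-hydroxyphenyl)prop-2-en-1-one | CC(C)=CCc1cc(C(=O)/C=C/c2ccc(O)cc2)c(O)c(CC=C(C)C)c1O | target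

**Count**

Total steps: 12. Longest linear sequence: 8 steps (1, 2, 3, 6, 7, 8, 11, 12).

**Steps most likely to fail**

Step 6. The photogenerated vinylketene may not be captured cleanly by 12 (ketene oligomerisation, acylation of the product phenol by further ketene), and the 1,4-diene or the phenol may undergo secondary photoreactions on long irradiation, so ring A may not form in useful amount. The fallback buys ring A and puts on both prenyl groups by directed metalation; it sets out from prenyl bromide 7 and returns to the route at 19. 1,3-bis(methoxymethoxy)benzene F1 is lithiated between the two acetal oxygens (n-BuLi, THF, 0 °C) to [2,6-bis(methoxymethoxy)phenyl]lithium F2. Alkylation with 7 (CuI cat.) gives 1,3-bis(methoxymethoxy)-2-(3-methylbut-2-en-1-yl)benzene F3. A second lithiation ortho to one MOM ether (n-BuLi, TMEDA, THF) gives [2,4-bis(methoxymethoxy)-3-(3-methylbut-2-en-1-yl)phenyl]lithium F4, and alkylation with 7 (CuI cat.) delivers 19.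

Step 11. Deprotonation at the benzylic and allylic CH2 groups of the prenyl chains may compete with ring metalation at C1', or the aryllithium may add in conjugate fashion to the cinnamoyl amide. The fallback avoids any aryl anion; it sets out from diol 18 and returns at 25.
- Magnesium-mediated ortho-formylation (MgCl2, Et3N, paraformaldehyde, MeCN, reflux) should place CHO on the only free position ortho to a hydroxyl and give 2,4-dihydroxy-3,5-bis(3-methylbut-2-en-1-yl)benzaldehyde F5.
- NaH and MOMCl give 2,4-bis(methoxymethoxy)-3,5-bis(3-methylbut-2-en-1-yl)benzaldehyde F6.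
- MeMgBr in THF gives 1-[2,4-bis(methoxymethoxy)-3,5-bis(3-methylbut-2-en-1-yl)phenyl]ethan-1-ol F7.
- Dess–Martin periodinane gives 1-[2,4-bis(methoxymethoxy)-3,5-bis(3-methylbut-2-en-1-yl)phenyl]ethan-1-one F8.
- Claisen–Schmidt condensation of F8 with 4-(methoxymethoxy)benzaldehyde F9 (KOH, EtOH, rt) gives the (E)-chalcone 25.

Step 1. The β,γ-double bond of aldehyde 3 may migrate into conjugation, or 3 may be lost by self-condensation, before the ylide adds, and the skipped dienone may isomerise under the reaction conditions. The fallback never passes through 3; it sets out from enyne 9 through its lithium acetylide 10 and returns at 4. Addition of 10 to acetaldehyde gives 7-methyloct-6-en-3-yn-2-ol F10. Trans-selective hydroalumination of the propargylic alcohol with NaAlH2(OCH2CH2OMe)2 in THF gives (E)-7-methylocta-3,6-dien-2-ol F11. Oxidation of the allylic alcohol with MnO2 in CH2Cl2 gives enone 4.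

**Further compounds**

F1 | step 6 | 1,3-bis(methoxymethoxy)benzene | COCOc1cccc(OCOC)c1
F2 | step 6 | [2,6-bis(methoxymethoxy)phenyl]lithium | [Li]c1c(OCOC)cccc1OCOC
F3 | step 6 | 1,3-bis(methoxymethoxy)-2-(3-methylbut-2-en-1-yl)benzene | COCOc1cccc(OCOC)c1CC=C(C)C
F4 | step 6 | [2,4-bis(methoxymethoxy)-3-(3-methylbut-2-en-1-yl)phenyl]lithium | [Li]c1ccc(OCOC)c(CC=C(C)C)c1OCOC
F5 | step 11 | 2,4-dihydroxy-3,5-bis(3-methylbut-2-en-1-yl)benzaldehyde | O=Cc1cc(CC=C(C)C)c(O)c(CC=C(C)C)c1O
F6 | step 11 | 2,4-bis(methoxymethoxy)-3,5-bis(3-methylbut-2-en-1-yl)benzaldehyde | COCOc1c(CC=C(C)C)cc(C=O)c(OCOC)c1CC=C(C)C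
F7 | step 11 | 1-[2,4-bis(methoxymethoxy)-3,5-bis(3-methylbut-2-en-1-yl)phenyl]ethan-1-ol (racemic) | CC(O)c1cc(CC=C(C)C)c(OCOC)c(CC=C(C)C)c1OCOC
F8 | step 11 | 1-[2,4-bis(methoxymethoxy)-3,5-bis(3-methylbut-2-en-1-yl)phenyl]ethan-1-one | CC(=O)c1cc(CC=C(C)C)c(OCOC)c(CC=C(C)C)c1OCOC
F9 | step 11 | 4-(methoxymethoxy)benzaldehyde | COCOc1ccc(C=O)cc1
F10 | step 1 | 7-methyloct-6-en-3-yn-2-ol (racemic) | CC(O)C#CCC=C(C)C
F11 | step 1 | (E)-7-methylocta-3,6-dien-2-ol (racemic) | CC(O)/C=C/CC=C(C)C
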